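Ring A (C4a, C5, C6, C7, C8, C8a) and the pyrone on C6 are read as two triacetic-lactone units joined head to tail. C6 comes from the 6-methyl group of the pyrone that survives. C7, C8, C8a, C4a and C5 are C2 to C6 of a second pyrone, whose methyl becomes the C5 methyl. One operation joins lithiated 4-methoxy-6-methyl-2-pyrone to the lactone carbonyl of 4-benzyloxy-6-methyl-2-pyrone (C6–C7) and recloses the chain by aldol condensation (C6–C5). The arylpyrone formed already carries the methyl ether; the benzyl ether marks the future lactone oxygen. Silylation, debenzylation and a carbene-catalysed annulation that sets C4 complete the dihydrocoumarin.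

Key step: step 2

Assumption: the aminoindanol-derived triazolium salt is available as both antipodes; the (5aR,10bS) form is written for the 4R lactone from the usual face-shielding model, and its mirror image would be taken if the sense of induction proves opposite.

Step 1
Reactants: 1 4-hydroxy-6-methyl-2H-pyran-2-one; 2 benzyl alcohol
Product: 3 4-(benzyloxy)-6-methyl-2H-pyran-2-one
Conditions: PPh3, DIAD, THF, 0 °C to rt
Reagents that add atoms: none
Why: Mitsunobu reaction, in which the acidic 4-hydroxy-2-pyrone (a vinylogous carboxylic acid) is alkylated on O4 by the benzyloxyphosphonium ion, avoiding the C3-benzylation that accompanies benzyl halide and base.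

Step 2
Reactants: 4 4-methoxy-6-methyl-2H-pyran-2-one; 3 4-(benzyloxy)-6-methyl-2H-pyran-2-one
Product: 8 6-[4-(benzyloxy)-2-hydroxy-6-methylphenyl]-4-methoxy-2H-pyran-2-one, via lithiated methoxypyrone 5 (not isolated), via open-chain enedione 6 (not isolated), via cyclic aldol 7 (not isolated)
Conditions: LiN(i-Pr)2 (1.05 equiv), THF, −78 °C, 30 min; then 3 (1.5 equiv), −78 °C to rt; 1 M HCl
Reagents that add atoms: none
Why: Proposed new method: LiN(i-Pr)2 removes a proton from the 6-methyl group of 4 to give the extended enolate 5, which should add to the lactone carbonyl C2 of 3 (Claisen-type acylation); collapse of the adduct opens the ring to the enolate of 6, a proton shift places the charge on the methylene flanked by the pyrone and the new ketone, and this carbon adds to the released methyl ketone (aldol, 7) before loss of water and enolisation give the phenoxide of 8. The closest known reaction types are the condensation of lithiated ortho-toluates with 4-alkoxy-6-methyl-2-pyrones, the base-mediated aldol aromatisation of pyrone-capped polyketide chains and carbanion-induced ring transformations of 2-pyranones into arenes, but a pyrone-onto-pyrone version is not established. Ring A closes in a 6-(enolendo)-exo-trig aldol addition, which is geometrically prepared because the C3=C4 double bond inherited from 3 holds the carbanion and the methyl ketone cis. No stereocentre is created, the two centres of 7 being erased on aromatisation. The step needs carbonyl attack in preference to conjugate addition at C4 or C6 of 3, which is expected because both positions are fully substituted and donor-deactivated and their adducts can revert whereas the carbonyl adduct drains irreversibly to the arene, and it needs the most acidic carbon to pair with the unconjugated methyl ketone, which the chain itself dictates. It also needs the two pyrones to keep their roles although they are equally acidic, which the substrates do not secure and which rests on complete pre-lithiation of 4, low temperature and an excess of 3.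

Step 3
Reactants: 8 6-[4-(benzyloxy)-2-hydroxy-6-methylphenyl]-4-methoxy-2H-pyran-2-one
Product: 9 6-{4-(benzyloxy)-2-[(tert-butyldimethylsilyl)oxy]-6-methylphenyl}-4-methoxy-2H-pyran-2-one
Conditions: TBSCl, imidazole, DMF, rt
Reagents that add atoms: tert-butyldimethylsilyl chloride, CC(C)(C)[Si](C)(C)Cl
Why: Standard silylation of the only free phenol (the later C7–OH), placed here so that in step 6 the carbon between the two oxygens (the later C8) is shielded and only the other oxygen can lactonise.

Step 4
Reactants: 9 6-{4-(benzyloxy)-2-[(tert-butyldimethylsilyl)oxy]-6-methylphenyl}-4-methoxy-2H-pyran-2-one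
Product: 10 6-{2-[(tert-butyldimethylsilyl)oxy]-4-hydroxy-6-methylphenyl}-4-methoxy-2H-pyran-2-one
Conditions: H2 (1 atm), Pd/C (10 wt %), EtOAc, rt
Reagents that add atoms: none
Why: Catalytic hydrogenolysis of an aryl benzyl ether, which in neutral ethyl acetate should leave the aryl silyl ether and the 4-methoxy-2-pyrone untouched if stopped after uptake of one equivalent of hydrogen.

Step 5
Reactants: 11 (2E)-3-(4-hydroxyphenyl)prop-2-enal
Product: 12 (2E)-3-{4-[(tert-butyldimethylsilyl)oxy]phenyl}prop-2-enal
Conditions: TBSCl, imidazole, CH2Cl2, rt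
Reagents that add atoms: tert-butyldimethylsilyl chloride, CC(C)(C)[Si](C)(C)Cl
Why: Silylation of a phenol, which keeps the enal's own hydroxyl from being acylated by the acyl azolium or oxidised in step 6 and leaves the E-alkene unchanged.

Step 6
Reactants: 10 6-{2-[(tert-butyldimethylsilyl)oxy]-4-hydroxy-6-methylphenyl}-4-methoxy-2H-pyran-2-one; 12 (2E)-3-{4-[(tert-butyldimethylsilyl)oxy]phenyl}prop-2-enal
Product: 13 (4R)-7-[(tert-butyldimethylsilyl)oxy]-4-{4-[(tert-butyldimethylsilyl)oxy]phenyl}-6-(4-methoxy-2-oxo-2H-pyran-6-yl)-5-methyl-3,4-dihydro-2H-chromen-2-one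
Conditions: (5aR,10bS)-2-mesityl-5a,10b-dihydro-4H,6H-indeno[2,1-b][1,2,4]triazolo[4,3-d][1,4]oxazin-2-ium tetrafluoroborate (10 mol %), 3,3',5,5'-tetra-tert-butyldiphenoquinone (1.2 equiv), i-Pr2NEt (0.5 equiv), 4 Å MS, toluene, rt
Reagents that add atoms: none
Why: Carbene-catalysed oxidative [3+3] annulation of an enal with an electron-rich phenol (acyl azolium Michael addition and lactonisation, Coates–Claisen type), in which the Breslow intermediate of 12 is oxidised to the α,β-unsaturated acyl azolium, the phenol of 10 delivers its free ortho carbon para to the silyloxy group to the β-carbon and its oxygen then acylates with release of the carbene, the C4 configuration being set by the aminoindanol backbone that shields one face of the acyl azolium.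

Step 7
Reactants: 13 (4R)-7-[(tert-butyldimethylsilyl)oxy]-4-{4-[(tert-butyldimethylsilyl)oxy]phenyl}-6-(4-methoxy-2-oxo-2H-pyran-6-yl)-5-methyl-3,4-dihydro-2H-chromen-2-one
Product: 14 (4R)-7-hydroxy-4-(4-hydroxyphenyl)-6-(4-methoxy-2-oxo-2H-pyran-6-yl)-5-methyl-3,4-dihydro-2H-chromen-2-one
Conditions: HF·pyridine, THF, 0 °C to rt
Reagents that add atoms: none
Why: Fluoride-mediated desilylation of both aryl silyl ethers under weakly acidic conditions, which should keep the aryl lactone closed and cannot affect C4 because this centre is not enolisable.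

Compound list

1 | 4-hydroxy-6-methyl-2H-pyran-2-one (triacetic acid lactone) | Cc1cc(O)cc(=O)o1 | starting material
2 | benzyl alcohol | OCc1ccccc1 | starting material
3 | 4-(benzyloxy)-6-methyl-2H-pyran-2-one | Cc1cc(OCc2ccccc2)cc(=O)o1 | intermediate
4 | 4-methoxy-6-methyl-2H-pyran-2-one | COc1cc(C)oc(=O)c1 | starting material
5 | 6-(lithiomethyl)-4-methoxy-2H-pyran-2-one (extended lithium enolate of 4) | [Li]Cc1cc(OC)cc(=O)o1 | intermediate (not isolated)
6 | 6-[(3E)-4-(benzyloxy)-2,6-dioxohept-3-en-1-yl]-4-methoxy-2H-pyran-2-one (present as its lithium enolate; ketone and methylene cis on the double bond) | COc1cc(CC(=O)/C=C(/OCc2ccccc2)CC(C)=O)oc(=O)c1 | intermediate (not isolated)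
7 | 6-[4-(benzyloxy)-6-hydroxy-6-methyl-2-oxocyclohex-3-en-1-yl]-4-methoxy-2H-pyran-2-one (diastereomer mixture, both centres lost on aromatisation) | COc1cc(C2C(=O)C=C(OCc3ccccc3)CC2(C)O)oc(=O)c1 | intermediate (not isolated)
8 | 6-[4-(benzyloxy)-2-hydroxy-6-methylphenyl]-4-methoxy-2H-pyran-2-one | COc1cc(-c2c(C)cc(OCc3ccccc3)cc2O)oc(=O)c1 | intermediate
9 | 6-{4-(benzyloxy)-2-[(tert-butyldimethylsilyl)oxy]-6-methylphenyl}-4-methoxy-2H-pyran-2-one | COc1cc(-c2c(C)cc(OCc3ccccc3)cc2O[Si](C)(C)C(C)(C)C)oc(=O)c1 | intermediate
10 | 6-{2-[(tert-butyldimethylsilyl)oxy]-4-hydroxy-6-methylphenyl}-4-methoxy-2H-pyran-2-one | COc1cc(-c2c(C)cc(O)cc2O[Si](C)(C)C(C)(C)C)oc(=O)c1 | intermediate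
11 | (2E)-3-(4-hydroxyphenyl)prop-2-enal (4-hydroxycinnamaldehyde) | O=C/C=C/c1ccc(O)cc1 | starting material
12 | (2E)-3-{4-[(tert-butyldimethylsilyl)oxy]phenyl}prop-2-enal | O=C/C=C/c1ccc(O[Si](C)(C)C(C)(C)C)cc1 | intermediate
13 | (4R)-7-[(tert-butyldimethylsilyl)oxy]-4-{4-[(tert-butyldimethylsilyl)oxy]phenyl}-6-(4-methoxy-2-oxo-2H-pyran-6-yl)-5-methyl-3,4-dihydro-2H-chromen-2-one | COc1cc(-c2c(O[Si](C)(C)C(C)(C)C)cc3c(c2C)[C@@H](c2ccc(O[Si](C)(C)C(C)(C)C)cc2)CC(=O)O3)oc(=O)c1 | intermediate
14 | (4R)-7-hydroxy-4-(4-hydroxyphenyl)-6-(4-methoxy-2-oxo-2H-pyran-6-yl)-5-methyl-3,4-dihydro-2H-chromen-2-one | COc1cc(-c2c(O)cc3c(c2C)[C@@H](c2ccc(O)cc2)CC(=O)O3)oc(=O)c1 | target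

Total step count: 7
Longest linear sequence: 6 steps (1 → 3 → 8 → 9 → 10 → 13 → 14)

Steps most likely to fail

1. Step 2. Proton transfer between 5 and 3 may exchange the roles of the two pyrones before carbon–carbon bond formation, or the carbanion may add reversibly in conjugate fashion and never reach the lactone carbonyl. The fallback differentiates the partners by acidity and closes the ring by olefination. It sets out from 4: Wohl–Ziegler bromination (NBS, dibenzoyl peroxide, PhCF3, reflux) gives 6-(bromomethyl)-4-methoxy-2H-pyran-2-one F1, and Michaelis–Arbuzov reaction with triethyl phosphite gives diethyl [(4-methoxy-2-oxo-2H-pyran-6-yl)methyl]phosphonate F2. The lithium salt of F2 (LiN(SiMe3)2, THF, −78 °C to reflux) is the only carbanion present beside 3; it is acylated by the enol-lactone carbonyl of 3 and closes ring A by intramolecular Horner–Wadsworth–Emmons olefination (the phosphonate form of the Fujimoto–Belleau annulation). The dienone formed tautomerises to 8, where the route is rejoined.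

2. Step 6. The phenol may be acylated on oxygen to an aryl cinnamate that does not go on to the C–C bond, or the facial selectivity may be poor at the hindered carbon next to the C5 methyl. The fallback makes the C4–C4a bond by iminium catalysis. It sets out from 10 and 12: a diarylprolinol trimethylsilyl ether (the antipode that delivers 4R) with benzoic acid in toluene should effect Friedel–Crafts alkylation and hemiacetalisation to (4R)-7-[(tert-butyldimethylsilyl)oxy]-4-{4-[(tert-butyldimethylsilyl)oxy]phenyl}-6-(4-methoxy-2-oxo-2H-pyran-6-yl)-5-methyl-3,4-dihydro-2H-chromen-2-ol F3, a mixture of anomers. Oxidation of the lactol with TEMPO and PhI(OAc)2 in CH2Cl2 returns to the route at 13.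

3. Step 4. Hydrogen may add to the C5=C6 bond of the pyrone, or the silyl ether may be lost during a slow hydrogenolysis. The fallback cleaves the benzyl ether without hydrogen. It sets out from 9: BCl3 with pentamethylbenzene as cation scavenger in CH2Cl2 at −78 °C (Lewis-acid debenzylation) is expected to spare the silyl ether and the methyl ether and gives 10 directly. No new compound arises (F0).

Further compounds

F1 | step 2 | 6-(bromomethyl)-4-methoxy-2H-pyran-2-one | COc1cc(CBr)oc(=O)c1
F2 | step 2 | diethyl [(4-methoxy-2-oxo-2H-pyran-6-yl)methyl]phosphonate | CCOP(=O)(Cc1cc(OC)cc(=O)o1)OCC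
F3 | step 6 | (4R)-7-[(tert-butyldimethylsilyl)oxy]-4-{4-[(tert-butyldimethylsilyl)oxy]phenyl}-6-(4-methoxy-2-oxo-2H-pyran-6-yl)-5-methyl-3,4-dihydro-2H-chromen-2-ol (anomer mixture) | COc1cc(-c2c(O[Si](C)(C)C(C)(C)C)cc3c(c2C)[C@@H](c2ccc(O[Si](C)(C)C(C)(C)C)cc2)CC(O)O3)oc(=O)c1
F0 | step 4 | none | none
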